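## Retrosynthetic overview

- **Feature:** rings A and C are each a benzene-1,3,5-triol with ring B on C1' and oxygen on C2', C4' and C6'. This alternating pattern is that of a folded triketide whose starter is an arylacetyl unit with ring B as the aryl group.
- **Key disconnection:** both C1'–C2' bonds (benzylic carbon to ester carbon) are cut at once. This unfolds A and C into two 3,5-dioxohexanoate arms on C2 and C4 of a tribenzylated ring B.
- **Arms:** C4–C5 of each arm joins the γ-carbanion of methyl acetoacetate to a Weinreb amide of the ring B diacetic acid. That acid goes back to 2,4-diacetylphloroglucinol by an oxidative aryl shift and O-benzylation.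
- **Order of rings:** B is bought; A and C are closed together in one flask.
- **Endgame:** the C4' hydroxyls are silylated and one ortho hydroxyl of A is tied to one of C by a disiloxane bridge. The two ortho hydroxyls left over are sulfated as trichloroethyl esters, followed by fluoride and transfer hydrogenolysis.

Key step: step 5

Assumption: the target SMILES assigns no configuration to the two hindered biaryl axes and draws the sulfates as free acids, so only the constitution is aimed at (the bridge used later would place both sulfates on the same face of ring B) and the acid form is released from its ammonium salt at the very end.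

## Route

Step 1
Reactants: 1 2,4-diacetylphloroglucinol; 2 benzyl bromide
Product: 3 1,1'-[2,4,6-tris(benzyloxy)-1,3-phenylene]diethanone
Conditions: BnBr (4 equiv), K2CO3 (5 equiv), DMF, 70 °C
Reagents that add atoms: benzyl bromide, BrCc1ccccc1
Why: Williamson ether synthesis, in which K2CO3 in a dipolar aprotic solvent fully ionises the three acidic, acyl-chelated phenols and so favours O- over C-benzylation at the one free ring carbon, while heating carries the hindered central hydroxyl through.

Step 2
Reactants: 3 1,1'-[2,4,6-tris(benzyloxy)-1,3-phenylene]diethanone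
Product: 4 dimethyl 2,2'-[2,4,6-tris(benzyloxy)-1,3-phenylene]diacetate
Conditions: Tl(NO3)3·3H2O (2.2 equiv), 70% aq. HClO4, MeOH/CH2Cl2, rt
Reagents that add atoms: methanol, CO
Why: Oxidative 1,2-aryl migration of aryl methyl ketones with thallium trinitrate (McKillop–Taylor rearrangement), in which oxythallation of each enol is followed by the shift of the very electron-rich aryl group with loss of TlNO3 and capture by methanol, under conditions that benzyl aryl ethers tolerate.

Step 3
Reactants: 4 dimethyl 2,2'-[2,4,6-tris(benzyloxy)-1,3-phenylene]diacetate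
Product: 5 2,2'-[2,4,6-tris(benzyloxy)-1,3-phenylene]bis(N-methoxy-N-methylacetamide)
Conditions: MeNH(OMe)·HCl (5 equiv), i-PrMgCl (10 equiv), THF, −20 → 0 °C
Reagents that add atoms: N,O-dimethylhydroxylamine hydrochloride, CNOC.Cl
Why: Weinreb amide synthesis by direct aminolysis of the esters with the chloromagnesium amide, which works on enolisable arylacetates because the ester carbonyls stand one CH2 away from the hindered ring and the amide is held as its magnesium chelate.

Step 4
Reactants: 5 2,2'-[2,4,6-tris(benzyloxy)-1,3-phenylene]bis(N-methoxy-N-methylacetamide); 6 methyl acetoacetate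
Product: 8 dimethyl 6,6'-[2,4,6-tris(benzyloxy)-1,3-phenylene]bis(3,5-dioxohexanoate), via methyl acetoacetate dianion 7 (not isolated)
Conditions: 6 (5 equiv), NaH, THF, 0 °C, then n-BuLi, 0 °C; add 5, −78 → 0 °C; cold 1 M HCl
Reagents that add atoms: methyl acetoacetate, COC(=O)CC(C)=O
Why: γ-Acylation of the acetoacetate dianion (Weiler dianion chemistry) by a Weinreb amide, in which the more basic terminal carbanion adds and the chelated tetrahedral adduct holds until the quench, so that neither over-addition nor protonation of the dianion by the acidic product takes place.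

Step 5
Reactants: 8 dimethyl 6,6'-[2,4,6-tris(benzyloxy)-1,3-phenylene]bis(3,5-dioxohexanoate)
Product: 9 1,3,5-tris(benzyloxy)-2,4-bis(2,4,6-trihydroxyphenyl)benzene
Conditions: t-BuOK (10 equiv), degassed DMF, Ar, 0 → 60 °C; then cold 1 M HCl
Reagents that add atoms: none
Why: Excess t-BuOK turns each arm into its C2,C4-bis(enolate), a resting state whose ester is switched off, so the monoenolate that would lactonise through the C5 oxygen to a 4-hydroxy-2-pyranone is present only in traces, and t-BuOK is too weak to take the third proton, which an amide base would remove to freeze the arm as an inert trianion. The t-BuOH formed shuttles protons and gives a small share of the isomeric C4,C6-dianion, in which C2 is protonated, the ester is a normal electrophile and benzylic C6 (the future C1') is by far the most nucleophilic atom; it adds to the ester carbon C1 (the future C2'), methoxide leaves, and the cyclohexane-1,3,5-trione enolises to the phloroglucinolate, which makes the C-acylation irreversible and drains the equilibria. The reaction is an intramolecular Claisen (Dieckmann-type) condensation, known for polyketo esters giving phloroglucinols, for the terminal acylation of β-diketone dianions by esters, and for 6-aryl-5-oxohexanoates with 2,6-disubstituted aryl groups, which t-BuOK in DMF closes to 2-arylcyclohexane-1,3-diones. Rings A and C each close in the 6-(enolendo)-exo-trig mode, independently of one another, and no other carbon–carbon closure to a five- or six-membered ring is open to either arm. No stereocentre is formed, and the two new biaryl axes carry symmetric outer rings at this stage. The selectivity needed is C- over O-acylation, secured by the acidity that ring B and the C5 ketone lend to C6 and by keeping more than two equivalents of base per arm throughout.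

Step 6
Reactants: 9 1,3,5-tris(benzyloxy)-2,4-bis(2,4,6-trihydroxyphenyl)benzene
Product: 10 1,3,5-tris(benzyloxy)-2,4-bis[2,6-dihydroxy-4-(triisopropylsilyloxy)phenyl]benzene
Conditions: i-Pr3SiCl (2.1 equiv), imidazole, DMF, 0 °C
Reagents that add atoms: triisopropylsilyl chloride, CC(C)[Si](Cl)(C(C)C)C(C)C
Why: Sterically controlled O-silylation, in which each C4' hydroxyl, flanked by two ring hydrogens, should react far faster with the bulky chlorosilane than the C2' and C6' hydroxyls, which lie against the perpendicular ring B and its benzyloxy groups.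

Step 7
Reactants: 10 1,3,5-tris(benzyloxy)-2,4-bis[2,6-dihydroxy-4-(triisopropylsilyloxy)phenyl]benzene
Product: 11 disiloxane-bridged diol: 10 in which one ortho oxygen of ring A and the ortho oxygen of ring C on the same face of ring B are joined through Si(i-Pr)2–O–Si(i-Pr)2 (12-membered ring, mirror-symmetric), with one ortho hydroxyl per outer ring left free
Conditions: (i-Pr2SiCl)2O (1.0 equiv, slow addition), imidazole, DMF (0.005 M), rt → 40 °C
Reagents that add atoms: 1,3-dichloro-1,1,3,3-tetraisopropyldisiloxane, CC(C)[Si](Cl)(C(C)C)O[Si](Cl)(C(C)C)C(C)C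
Why: Cyclic disiloxane (TIPDS) protection by twofold O-silylation, known for capping two neighbouring phenols of calixarenes: the two ortho hydroxyls of one outer ring lie on opposite faces of ring B and cannot be spanned by the Si–O–Si unit, whereas one hydroxyl of ring A and one of ring C on the same face lie about 5 Å apart, so after the first Si–O bond the second closes the 12-membered ring under high dilution and leaves exactly one free ortho hydroxyl on each outer ring.

Step 8
Reactants: 11 disiloxane-bridged diol; 12 2,2,2-trichloroethyl chlorosulfate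
Product: 13 bis(2,2,2-trichloroethyl sulfate) of 11 (both free ortho hydroxyls converted into OSO2OCH2CCl3)
Conditions: 12 (5 equiv), Et3N, DMAP, THF, 0 °C → rt
Reagents that add atoms: 2,2,2-trichloroethyl chlorosulfate, ClS(=O)(=O)OCC(Cl)(Cl)Cl
Why: Sulfation of phenols as protected sulfate diesters (DMAP-assisted sulfuryl transfer from the chlorosulfate), in which only the two wanted hydroxyls are free, so that an excess of reagent can be used, no site selectivity is asked of the step and the neutral diester can be purified on silica.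

Step 9
Reactants: 13 bis(2,2,2-trichloroethyl sulfate) of 11
Product: 14 1,3,5-tris(benzyloxy)-2,4-bis[2,4-dihydroxy-6-(2,2,2-trichloroethoxysulfonyloxy)phenyl]benzene
Conditions: Et3N·3HF, THF, rt
Reagents that add atoms: none
Why: Fluoride-induced cleavage of aryl silyl ethers, in which the mildly acidic amine–HF complex removes both triisopropylsilyl groups and the disiloxane bridge through the good phenoxide leaving groups and avoids the basic medium in which trichloroethyl sulfates lose HCl.

Step 10
Reactants: 14 1,3,5-tris(benzyloxy)-2,4-bis[2,4-dihydroxy-6-(2,2,2-trichloroethoxysulfonyloxy)phenyl]benzene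
Product: 16 2,4-bis[2,4-dihydroxy-6-(sulfooxy)phenyl]benzene-1,3,5-triol (target), via diammonium bis-sulfate 15 (not isolated)
Conditions: 10% Pd/C, HCO2NH4 (excess), MeOH, rt; filter; Dowex 50W (H+ form), H2O, 0 °C; freeze-dry
Reagents that add atoms: none
Why: Catalytic transfer hydrogenolysis, in which Pd/C with ammonium formate reductively fragments the two trichloroethyl sulfate esters and cleaves the three benzyl aryl ethers in the same flask without touching the aryl O–S bonds, after which cold cation exchange turns the ammonium salt into the acid form drawn.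

## Compound list

1 | 2,4-diacetylphloroglucinol | CC(=O)c1c(O)cc(O)c(C(C)=O)c1O | starting material
2 | benzyl bromide | BrCc1ccccc1 | starting material
3 | 1,1'-[2,4,6-tris(benzyloxy)-1,3-phenylene]diethanone | CC(=O)c1c(OCc2ccccc2)cc(OCc2ccccc2)c(C(C)=O)c1OCc1ccccc1 | intermediate
4 | dimethyl 2,2'-[2,4,6-tris(benzyloxy)-1,3-phenylene]diacetate | COC(=O)Cc1c(OCc2ccccc2)cc(OCc2ccccc2)c(CC(=O)OC)c1OCc1ccccc1 | intermediate
5 | 2,2'-[2,4,6-tris(benzyloxy)-1,3-phenylene]bis(N-methoxy-N-methylacetamide) | CON(C)C(=O)Cc1c(OCc2ccccc2)cc(OCc2ccccc2)c(CC(=O)N(C)OC)c1OCc1ccccc1 | intermediate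
6 | methyl acetoacetate | COC(=O)CC(C)=O | starting material
7 | sodium lithium dianion of methyl acetoacetate | [Na+].[Li+].C=C([O-])C=C([O-])OC | intermediate
8 | dimethyl 6,6'-[2,4,6-tris(benzyloxy)-1,3-phenylene]bis(3,5-dioxohexanoate) | COC(=O)CC(=O)CC(=O)Cc1c(OCc2ccccc2)cc(OCc2ccccc2)c(CC(=O)CC(=O)CC(=O)OC)c1OCc1ccccc1 | intermediate
9 | 1,3,5-tris(benzyloxy)-2,4-bis(2,4,6-trihydroxyphenyl)benzene | Oc1cc(O)c(-c2c(OCc3ccccc3)cc(OCc3ccccc3)c(-c3c(O)cc(O)cc3O)c2OCc2ccccc2)c(O)c1 | intermediate
10 | 1,3,5-tris(benzyloxy)-2,4-bis[2,6-dihydroxy-4-(triisopropylsilyloxy)phenyl]benzene | CC(C)[Si](C(C)C)(C(C)C)Oc1cc(O)c(-c2c(OCc3ccccc3)cc(OCc3ccccc3)c(-c3c(O)cc(O[Si](C(C)C)(C(C)C)C(C)C)cc3O)c2OCc2ccccc2)c(O)c1 | intermediate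
11 | disiloxane-bridged diol (A-ring and C-ring ortho oxygens on one face joined by Si(i-Pr)2–O–Si(i-Pr)2) | O1c2cc(O[Si](C(C)C)(C(C)C)C(C)C)cc(O)c2-c2c(OCc3ccccc3)cc(OCc3ccccc3)c(c2OCc2ccccc2)-c2c(O)cc(O[Si](C(C)C)(C(C)C)C(C)C)cc2O[Si](C(C)C)(C(C)C)O[Si]1(C(C)C)C(C)C | intermediate
12 | 2,2,2-trichloroethyl chlorosulfate | ClS(=O)(=O)OCC(Cl)(Cl)Cl | starting material
13 | bis(2,2,2-trichloroethyl sulfate) of 11 | O1c2cc(O[Si](C(C)C)(C(C)C)C(C)C)cc(OS(=O)(=O)OCC(Cl)(Cl)Cl)c2-c2c(OCc3ccccc3)cc(OCc3ccccc3)c(c2OCc2ccccc2)-c2c(OS(=O)(=O)OCC(Cl)(Cl)Cl)cc(O[Si](C(C)C)(C(C)C)C(C)C)cc2O[Si](C(C)C)(C(C)C)O[Si]1(C(C)C)C(C)C | intermediate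
14 | 1,3,5-tris(benzyloxy)-2,4-bis[2,4-dihydroxy-6-(2,2,2-trichloroethoxysulfonyloxy)phenyl]benzene | ClC(Cl)(Cl)COS(=O)(=O)Oc1cc(O)cc(O)c1-c1c(OCc2ccccc2)cc(OCc2ccccc2)c(-c2c(O)cc(O)cc2OS(=O)(=O)OCC(Cl)(Cl)Cl)c1OCc1ccccc1 | intermediate
15 | diammonium salt of the target bis-sulfate | [NH4+].[NH4+].[O-]S(=O)(=O)Oc1cc(O)cc(O)c1-c1c(O)cc(O)c(-c2c(O)cc(O)cc2OS(=O)(=O)[O-])c1O | intermediate
16 | 2,4-bis[2,4-dihydroxy-6-(sulfooxy)phenyl]benzene-1,3,5-triol (CNP0320583.0) | O=S(=O)(O)Oc1cc(O)cc(O)c1-c1c(O)cc(O)c(-c2c(O)cc(O)cc2OS(=O)(=O)O)c1O | target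

## Step count and risks

Total step count: 10. Longest linear sequence: 10 steps (1 → 16).

### Steps most likely to fail

**Step 5.**
- **What may go wrong:** the arms may stall as unreactive bis(enolates). They may acylate on the C5 enolate oxygen and lactonise. Only one arm may close. The methoxide released may cleave the chain in a retro-Claisen sense.
- **Fallback:** the two biaryl bonds are made by Suzuki–Miyaura coupling instead of building rings A and C. It sets out from 2.
  - Benzyl bromide 2 and phloroglucinol (K2CO3, DMF) give 1,3,5-tris(benzyloxy)benzene F1.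
  - N-Iodosuccinimide (2 equiv, MeCN) converts F1 into 1,3,5-tris(benzyloxy)-2,4-diiodobenzene F2.
  - In parallel, phloroglucinol is protected (MOMCl, NaH, DMF) as 1,3,5-tris(methoxymethoxy)benzene F3.
  - F3 is treated with n-BuLi and then i-PrOBpin in THF to give 2-[2,4,6-tris(methoxymethoxy)phenyl]-4,4,5,5-tetramethyl-1,3,2-dioxaborolane F4.
  - Twofold coupling of F2 with F4 (Pd(OAc)2, SPhos, K3PO4, toluene/H2O, 100 °C) gives 1,3,5-tris(benzyloxy)-2,4-bis[2,4,6-tris(methoxymethoxy)phenyl]benzene F5.
  - HCl in MeOH/THF frees the six hydroxyls, and the route is rejoined at 9.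

**Step 7.**
- **What may go wrong:** intermolecular silylation and oligomerisation may outrun closure of the 12-membered ring. A second bridge may cap the other face.
- **Fallback:** the tether is given up for a stoichiometry-limited sulfation. It sets out from 10.
  - 10 is treated with 12 (2.0 equiv, slow addition, Et3N, DMAP, THF, −20 °C).
  - The mixture of sulfation grades is separated on silica, and under-sulfated material is resubmitted.
  - The isomer with one ester on each outer ring is collected: 1,3,5-tris(benzyloxy)-2,4-bis[2-hydroxy-6-(2,2,2-trichloroethoxysulfonyloxy)-4-(triisopropylsilyloxy)phenyl]benzene F6.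
  - Et3N·3HF in THF removes the two silyl groups, and the route is rejoined at 14.

**Step 2.**
- **What may go wrong:** once the deactivating acetyl groups are gone, trivalent thallium may oxidise or nitrate the very electron-rich ring B. The second migration may also stay incomplete next to the hindered carbonyl.
- **Fallback:** the oxidative aryl shift is replaced by a reduction, dehydration and hydroboration sequence. It sets out from 3.
  - NaBH4 (THF/MeOH) gives 1,1'-[2,4,6-tris(benzyloxy)-1,3-phenylene]diethanol F7 as a mixture of diastereomers.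
  - Mild acid-catalysed dehydration (PPTS, toluene, heat) gives 1,3,5-tris(benzyloxy)-2,4-divinylbenzene F8.
  - Hydroboration–oxidation (9-BBN, THF; then NaOH, H2O2) gives 2,2'-[2,4,6-tris(benzyloxy)-1,3-phenylene]diethanol F9.
  - TEMPO (cat.) with PhI(OAc)2 in MeCN/H2O oxidises both primary alcohols to 2,2'-[2,4,6-tris(benzyloxy)-1,3-phenylene]diacetic acid F10.
  - Fischer esterification (MeOH, cat. H2SO4) rejoins the route at 4.

## Further compounds

F1 | step 5 | 1,3,5-tris(benzyloxy)benzene | C(Oc1cc(OCc2ccccc2)cc(OCc2ccccc2)c1)c1ccccc1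
F2 | step 5 | 1,3,5-tris(benzyloxy)-2,4-diiodobenzene | Ic1c(OCc2ccccc2)cc(OCc2ccccc2)c(I)c1OCc1ccccc1
F3 | step 5 | 1,3,5-tris(methoxymethoxy)benzene | COCOc1cc(OCOC)cc(OCOC)c1
F4 | step 5 | 2-[2,4,6-tris(methoxymethoxy)phenyl]-4,4,5,5-tetramethyl-1,3,2-dioxaborolane | COCOc1cc(OCOC)c(B2OC(C)(C)C(C)(C)O2)c(OCOC)c1
F5 | step 5 | 1,3,5-tris(benzyloxy)-2,4-bis[2,4,6-tris(methoxymethoxy)phenyl]benzene | COCOc1cc(OCOC)c(-c2c(OCc3ccccc3)cc(OCc3ccccc3)c(-c3c(OCOC)cc(OCOC)cc3OCOC)c2OCc2ccccc2)c(OCOC)c1
F6 | step 7 | 1,3,5-tris(benzyloxy)-2,4-bis[2-hydroxy-6-(2,2,2-trichloroethoxysulfonyloxy)-4-(triisopropylsilyloxy)phenyl]benzene | CC(C)[Si](C(C)C)(C(C)C)Oc1cc(O)c(-c2c(OCc3ccccc3)cc(OCc3ccccc3)c(-c3c(O)cc(O[Si](C(C)C)(C(C)C)C(C)C)cc3OS(=O)(=O)OCC(Cl)(Cl)Cl)c2OCc2ccccc2)c(OS(=O)(=O)OCC(Cl)(Cl)Cl)c1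
F7 | step 2 | 1,1'-[2,4,6-tris(benzyloxy)-1,3-phenylene]diethanol (mixture of diastereomers) | CC(O)c1c(OCc2ccccc2)cc(OCc2ccccc2)c(C(C)O)c1OCc1ccccc1
F8 | step 2 | 1,3,5-tris(benzyloxy)-2,4-divinylbenzene | C=Cc1c(OCc2ccccc2)cc(OCc2ccccc2)c(C=C)c1OCc1ccccc1
F9 | step 2 | 2,2'-[2,4,6-tris(benzyloxy)-1,3-phenylene]diethanol | OCCc1c(OCc2ccccc2)cc(OCc2ccccc2)c(CCO)c1OCc1ccccc1
F10 | step 2 | 2,2'-[2,4,6-tris(benzyloxy)-1,3-phenylene]diacetic acid | OC(=O)Cc1c(OCc2ccccc2)cc(OCc2ccccc2)c(CC(=O)O)c1OCc1ccccc1
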